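**Strategy.** Numbering the chain C1′ (benzylic, on ring A, the resorcinol ring) to C14′ (carbinol, on ring B, the pyrogallol ring), the 22-membered ring is opened at C3′–C4′. The key step exploits that this bond lies three carbons from ring A and is homoallylic to the C6′=C7′ E olefin. C1′–C3′ is therefore a latent allyl group and C4′ a primary homoallylic bromide. In one flask, 9-BBN hydroborates only the monosubstituted allyl alkene and an alkyl–alkyl Suzuki–Miyaura coupling closes the macrocycle, leaving nothing to erase. The precursor is an acyclic diaryl ether whose ring A bears allyl and whose ring B bears the silylated (R)-carbinol chain ending in CH2CH2Br.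

Key step: step 9

Assumption: the carbinol carbon is (R) (O > aryl > CH2 > H) and the olefin is E; compounds 1, 2, 4, 8 and 9 are taken as catalogue chemicals.

Step 1
Reactants: 1 3-bromo-5-methoxyphenol; 2 allyltributylstannane
Product: 3 3-methoxy-5-(prop-2-en-1-yl)phenol
Conditions: Pd(PPh3)4 (5 mol %), toluene, 110 °C
Reagents that add atoms: none
Why: Stille cross-coupling of an aryl bromide with an allylstannane runs under neutral conditions, so the free phenol needs no protection and the allyl double bond should not migrate into conjugation.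

Step 2
Reactants: 3 3-methoxy-5-(prop-2-en-1-yl)phenol; 4 4-bromo-3,5-dimethoxybenzaldehyde
Product: 5 3,5-dimethoxy-4-[3-methoxy-5-(prop-2-en-1-yl)phenoxy]benzaldehyde
Conditions: CuI (10 mol %), picolinic acid (20 mol %), K3PO4, DMSO, 90 °C
Reagents that add atoms: none
Why: Ullmann-type diaryl ether synthesis in which the para-formyl group activates the C–Br bond, the picolinate ligand system tolerates two ortho substituents and K3PO4 is too weak a base to isomerise the allyl group.

Step 3
Reactants: 5 3,5-dimethoxy-4-[3-methoxy-5-(prop-2-en-1-yl)phenoxy]benzaldehyde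
Product: 6 3,5-dihydroxy-4-[3-hydroxy-5-(prop-2-en-1-yl)phenoxy]benzaldehyde
Conditions: BBr3 (6 equiv), CH2Cl2, −78 → 0 °C; ice, aq. NaHCO3
Reagents that add atoms: none
Why: Lewis-acid cleavage of the three aryl methyl ethers (boron complexation, then SN2 attack of bromide on methyl) is placed where only a diaryl ether, a non-enolisable aldehyde and an allylarene are present, all of which should survive BBr3 at low temperature.

Step 4
Reactants: 6 3,5-dihydroxy-4-[3-hydroxy-5-(prop-2-en-1-yl)phenoxy]benzaldehyde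
Product: 7 4-[3-(prop-2-en-1-yl)-5-(triisopropylsilyloxy)phenoxy]-3,5-bis(triisopropylsilyloxy)benzaldehyde
Conditions: TIPSOTf (3.6 equiv), 2,6-lutidine, CH2Cl2, 0 °C → rt
Reagents that add atoms: triisopropylsilyl trifluoromethanesulfonate, CC(C)[Si](OS(=O)(=O)C(F)(F)F)(C(C)C)C(C)C
Why: O-silylation of phenols with a silyl triflate; the TIPS aryl ethers should withstand dialkylzinc/Ti(OiPr)4, 9-BBN and K3PO4·H2O and all fall to fluoride in the last step.

Step 5
Reactants: 8 oct-1-en-7-yne; 9 oxirane
Product: 12 (E)-deca-3,9-dien-1-ol, via alkenylalane 10 (not isolated), via lithium alanate 11 (not isolated)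
Conditions: i-Bu2AlH, heptane, 50 °C; n-BuLi, THF, −30 °C; oxirane, −30 °C → rt; aq. HCl
Reagents that add atoms: none
Why: syn-Hydroalumination of the terminal alkyne (much faster than that of the terminal alkene) gives the (E)-alkenylalane, whose ate complex opens oxirane with retention of geometry, so the E olefin of the target is set here.

Step 6
Reactants: 12 (E)-deca-3,9-dien-1-ol
Product: 13 (E)-10-bromodeca-1,7-diene
Conditions: CBr4, PPh3, CH2Cl2, 0 °C
Reagents that add atoms: tetrabromomethane, BrC(Br)(Br)Br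
Why: Appel reaction; SN2 displacement of the alkoxyphosphonium ion at a primary carbon leaves both double bonds untouched.

Step 7
Reactants: 7 4-[3-(prop-2-en-1-yl)-5-(triisopropylsilyloxy)phenoxy]-3,5-bis(triisopropylsilyloxy)benzaldehyde; 13 (E)-10-bromodeca-1,7-diene
Product: 16 (1R,8E)-11-bromo-1-{4-[3-(prop-2-en-1-yl)-5-(triisopropylsilyloxy)phenoxy]-3,5-bis(triisopropylsilyloxy)phenyl}undec-8-en-1-ol, via alkyldiethylborane 14 (not isolated), via dialkylzinc 15 (not isolated)
Conditions: 13 (2.5 equiv), Et2BH (from BH3·SMe2 + Et3B), Et2O, 0 °C → rt; Et2Zn (neat), 0 °C, then volatiles removed in vacuo; 7, Ti(OiPr)4 (2 equiv), (1S,2S)-1,2-bis(trifluoromethanesulfonamido)cyclohexane (8 mol %), toluene, −20 °C; aq. NH4Cl/HCl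
Reagents that add atoms: none
Why: Hydroboration of the monosubstituted alkene, boron–zinc exchange and titanium bis-sulfonamide-catalysed enantioselective addition of the functionalised dialkylzinc to the aryl aldehyde, in which the (1S,2S)-ligand directs alkyl transfer to the Re face and should set the (R)-carbinol, while the primary bromide and the E olefin are inert to dialkylzincs.

Step 8
Reactants: 16 (1R,8E)-11-bromo-1-{4-[3-(prop-2-en-1-yl)-5-(triisopropylsilyloxy)phenoxy]-3,5-bis(triisopropylsilyloxy)phenyl}undec-8-en-1-ol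
Product: 17 tert-butyldimethylsilyl ether of 16 (R at the carbinol carbon; E olefin)
Conditions: TBSOTf, 2,6-lutidine, CH2Cl2, −78 → 0 °C
Reagents that add atoms: tert-butyldimethylsilyl trifluoromethanesulfonate, CC(C)(C)[Si](C)(C)OS(=O)(=O)C(F)(F)F
Why: O-silylation of the secondary benzylic alcohol does not touch the C–O bond of the stereocentre and masks the hydroxyl against 9-BBN and base in the key step.

Step 9
Reactants: 17 tert-butyldimethylsilyl ether of 16
Product: 19 tris-O-triisopropylsilyl-O-tert-butyldimethylsilyl derivative of the target (R; E), via B-alkyl-9-BBN 18 (not isolated)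
Conditions: 9-BBN dimer (1.1 equiv B–H), THF, 0 °C → rt; then syringe-pump addition (12 h) to Pd(OAc)2 (15 mol %), PCy3 (30 mol %), K3PO4·H2O (3 equiv), THF (2 mM), rt
Reagents that add atoms: none
Why: 9-BBN adds anti-Markovnikov to the monosubstituted allyl alkene on ring A (the 1,2-disubstituted C6′=C7′ olefin reacts far more slowly) to give the primary B-alkyl-9-BBN 18; zerovalent palladium ligated by PCy3 then inserts into the primary C4′–Br bond by SN2-type oxidative addition, the hydroxide-activated borate transfers the C3′ alkyl group to palladium, and reductive elimination forms the C3′–C4′ bond. The closest known reaction type is the room-temperature palladium/trialkylphosphine alkyl–alkyl Suzuki–Miyaura coupling of primary alkyl bromides bearing β-hydrogens with B-alkyl-9-BBN reagents, run here intramolecularly in the manner of a B-alkyl Suzuki macrocyclisation. The 22-membered ring is closed end to end (formally an exo-tet substitution at C4′) under pseudo-high dilution by slow addition of 18 to the catalyst, and no smaller ring can compete because the reacting carbons sit at the two termini of the seco-chain. No stereocentre is created: the (R)-C14′ silyl ether is remote and configurationally inert, and the E geometry of C6′=C7′ is kept because the bromide is homoallylic, not allylic, so no π-allyl intermediate can form. The step needs chemoselective hydroboration (secured by the steric demand of 9-BBN), coupling in preference to β-hydride elimination from the homoallyl–palladium intermediate (secured by bulky, electron-rich PCy3 at room temperature) and cyclisation in preference to oligomerisation (secured by dilution).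

Step 10
Reactants: 19 tris-O-triisopropylsilyl-O-tert-butyldimethylsilyl derivative of the target
Product: 20 target
Conditions: Bu4NF (6 equiv), AcOH (6 equiv), THF, 0 → 40 °C
Reagents that add atoms: none
Why: Fluoride-mediated desilylation cleaves the three aryl and the one benzylic Si–O bond at silicon, so the (R)-carbinol and the E olefin are untouched, and the acetic acid buffer protects the liberated phenoxides.

**Compound list**

1 | 3-bromo-5-methoxyphenol | COc1cc(O)cc(Br)c1 | starting material
2 | allyltributylstannane | C=CC[Sn](CCCC)(CCCC)CCCC | starting material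
3 | 3-methoxy-5-(prop-2-en-1-yl)phenol | C=CCc1cc(O)cc(OC)c1 | intermediate
4 | 4-bromo-3,5-dimethoxybenzaldehyde | COc1cc(C=O)cc(OC)c1Br | starting material
5 | 3,5-dimethoxy-4-[3-methoxy-5-(prop-2-en-1-yl)phenoxy]benzaldehyde | C=CCc1cc(OC)cc(Oc2c(OC)cc(C=O)cc2OC)c1 | intermediate
6 | 3,5-dihydroxy-4-[3-hydroxy-5-(prop-2-en-1-yl)phenoxy]benzaldehyde | C=CCc1cc(O)cc(Oc2c(O)cc(C=O)cc2O)c1 | intermediate
7 | 4-[3-(prop-2-en-1-yl)-5-(triisopropylsilyloxy)phenoxy]-3,5-bis(triisopropylsilyloxy)benzaldehyde | C=CCc1cc(O[Si](C(C)C)(C(C)C)C(C)C)cc(Oc2c(O[Si](C(C)C)(C(C)C)C(C)C)cc(C=O)cc2O[Si](C(C)C)(C(C)C)C(C)C)c1 | intermediate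
8 | oct-1-en-7-yne | C=CCCCCC#C | starting material
9 | oxirane | C1CO1 | starting material
10 | (E)-diisobutyl(octa-1,7-dien-1-yl)alane | C=CCCCC/C=C/[Al](CC(C)C)CC(C)C | intermediate
11 | lithium (E)-butyldiisobutyl(octa-1,7-dien-1-yl)alanate | [Li+].C=CCCCC/C=C/[Al-](CCCC)(CC(C)C)CC(C)C | intermediate
12 | (E)-deca-3,9-dien-1-ol | OCC/C=C/CCCCC=C | intermediate
13 | (E)-10-bromodeca-1,7-diene | BrCC/C=C/CCCCC=C | intermediate
14 | [(E)-10-bromodec-7-en-1-yl]diethylborane | CCB(CC)CCCCCC/C=C/CCBr | intermediate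
15 | bis[(E)-10-bromodec-7-en-1-yl]zinc | BrCC/C=C/CCCCCC[Zn]CCCCCC/C=C/CCBr | intermediate
16 | (1R,8E)-11-bromo-1-{4-[3-(prop-2-en-1-yl)-5-(triisopropylsilyloxy)phenoxy]-3,5-bis(triisopropylsilyloxy)phenyl}undec-8-en-1-ol | C=CCc1cc(O[Si](C(C)C)(C(C)C)C(C)C)cc(Oc2c(O[Si](C(C)C)(C(C)C)C(C)C)cc(cc2O[Si](C(C)C)(C(C)C)C(C)C)[C@H](O)CCCCCC/C=C/CCBr)c1 | intermediate
17 | tert-butyldimethylsilyl ether of 16 (R; E) | C=CCc1cc(O[Si](C(C)C)(C(C)C)C(C)C)cc(Oc2c(O[Si](C(C)C)(C(C)C)C(C)C)cc(cc2O[Si](C(C)C)(C(C)C)C(C)C)[C@H](O[Si](C)(C)C(C)(C)C)CCCCCC/C=C/CCBr)c1 | intermediate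
18 | B-alkyl-9-BBN from 17 (boron on the terminal carbon of the former allyl group) | C1CCC2CCCC1B2CCCc1cc(O[Si](C(C)C)(C(C)C)C(C)C)cc(Oc2c(O[Si](C(C)C)(C(C)C)C(C)C)cc(cc2O[Si](C(C)C)(C(C)C)C(C)C)[C@H](O[Si](C)(C)C(C)(C)C)CCCCCC/C=C/CCBr)c1 | intermediate
19 | tris-O-triisopropylsilyl-O-tert-butyldimethylsilyl derivative of the target (R; E) | CC(C)[Si](C(C)C)(C(C)C)Oc1cc2cc(c1)Oc1c(O[Si](C(C)C)(C(C)C)C(C)C)cc(cc1O[Si](C(C)C)(C(C)C)C(C)C)[C@H](O[Si](C)(C)C(C)(C)C)CCCCCC/C=C/CCCCC2 | intermediate
20 | target | Oc1cc2cc(c1)Oc1c(O)cc(cc1O)[C@H](O)CCCCCC/C=C/CCCCC2 | target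

**Total step count:** 10
**Longest linear sequence:** 8 steps (steps 1, 2, 3, 4, 7, 8, 9, 10)

**Steps most likely to fail**

Step 9. β-Hydride elimination from the homoallyl–palladium intermediate (leading to a conjugated diene), protodeboronation, or oligomerisation may outrun ring closure. The fallback sets out from 17, returns at 19, and closes the same C3′–C4′ bond by carbanion alkylation:
- Bromide 17 is displaced with PhSO2Na (DMF, 60 °C) to give the homoallylic phenyl sulfone F1.
- 9-BBN hydroboration of the allyl group gives the B-alkyl-9-BBN sulfone F2 (not isolated), and NaBO3·4H2O oxidation gives the 3-arylpropan-1-ol sulfone F3.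
- I2, PPh3 and imidazole convert F3 into the primary iodide sulfone F4.
- Slow addition of F4 to LiN(i-Pr)2 in THF (−78 → 0 °C, high dilution) should let the α-sulfonyl carbanion at C4′ displace iodide at C3′ to give the macrocyclic sulfone F5.
- Reductive desulfonylation (Na/Hg, Na2HPO4, MeOH/THF, −20 °C) should then deliver 19.

Step 7. Facial selectivity of the alkyl transfer may be poor, for example through an uncatalysed background addition promoted by residual boranes. The fallback sets out from 16 of insufficient enantiomeric purity and returns at 16. Oxidation with Dess–Martin periodinane (CH2Cl2, NaHCO3) gives the aryl ketone F6. Corey–Bakshi–Shibata reduction with (S)-2-methyl-CBS-oxazaborolidine and catecholborane (toluene, −78 °C) should reset the (R)-carbinol, because the catalyst differentiates aryl from n-alkyl, and catecholborane at this temperature should leave both alkenes alone.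

Step 2. C–O bond formation at the doubly ortho-substituted carbon may be slow, with hydrodebromination competing. The fallback sets out from 3, returns at 5, and inverts the polarity of the ether synthesis:
- Tf2O and pyridine convert 3 into 3-methoxy-5-(prop-2-en-1-yl)phenyl triflate F7.
- Miyaura borylation (B2pin2, Pd(dppf)Cl2, KOAc, dioxane, 80 °C) gives the pinacol boronate F8.
- NaIO4/NH4OAc (acetone–water) frees the boronic acid F9.
- Chan–Lam coupling of F9 with commercial 4-hydroxy-3,5-dimethoxybenzaldehyde (Cu(OAc)2, pyridine, 4 Å sieves, air, CH2Cl2, rt) should give 5.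

**Further compounds**

F1 | step 9 | homoallylic phenyl sulfone from 17 (PhSO2 in place of Br) | C=CCc1cc(O[Si](C(C)C)(C(C)C)C(C)C)cc(Oc2c(O[Si](C(C)C)(C(C)C)C(C)C)cc(cc2O[Si](C(C)C)(C(C)C)C(C)C)[C@H](O[Si](C)(C)C(C)(C)C)CCCCCC/C=C/CCS(=O)(=O)c2ccccc2)c1
F2 | step 9 | B-alkyl-9-BBN sulfone | C1CCC2CCCC1B2CCCc1cc(O[Si](C(C)C)(C(C)C)C(C)C)cc(Oc2c(O[Si](C(C)C)(C(C)C)C(C)C)cc(cc2O[Si](C(C)C)(C(C)C)C(C)C)[C@H](O[Si](C)(C)C(C)(C)C)CCCCCC/C=C/CCS(=O)(=O)c2ccccc2)c1
F3 | step 9 | 3-arylpropan-1-ol sulfone | OCCCc1cc(O[Si](C(C)C)(C(C)C)C(C)C)cc(Oc2c(O[Si](C(C)C)(C(C)C)C(C)C)cc(cc2O[Si](C(C)C)(C(C)C)C(C)C)[C@H](O[Si](C)(C)C(C)(C)C)CCCCCC/C=C/CCS(=O)(=O)c2ccccc2)c1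
F4 | step 9 | primary iodide sulfone | ICCCc1cc(O[Si](C(C)C)(C(C)C)C(C)C)cc(Oc2c(O[Si](C(C)C)(C(C)C)C(C)C)cc(cc2O[Si](C(C)C)(C(C)C)C(C)C)[C@H](O[Si](C)(C)C(C)(C)C)CCCCCC/C=C/CCS(=O)(=O)c2ccccc2)c1
F5 | step 9 | macrocyclic sulfone (PhSO2 at C4′, both epimers) | CC(C)[Si](C(C)C)(C(C)C)Oc1cc2cc(c1)Oc1c(O[Si](C(C)C)(C(C)C)C(C)C)cc(cc1O[Si](C(C)C)(C(C)C)C(C)C)[C@H](O[Si](C)(C)C(C)(C)C)CCCCCC/C=C/CC(S(=O)(=O)c1ccccc1)CCC2
F6 | step 7 | aryl ketone from 16 | C=CCc1cc(O[Si](C(C)C)(C(C)C)C(C)C)cc(Oc2c(O[Si](C(C)C)(C(C)C)C(C)C)cc(cc2O[Si](C(C)C)(C(C)C)C(C)C)C(=O)CCCCCC/C=C/CCBr)c1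
F7 | step 2 | 3-methoxy-5-(prop-2-en-1-yl)phenyl triflate | C=CCc1cc(OC)cc(OS(=O)(=O)C(F)(F)F)c1
F8 | step 2 | 2-[3-methoxy-5-(prop-2-en-1-yl)phenyl]-4,4,5,5-tetramethyl-1,3,2-dioxaborolane | C=CCc1cc(OC)cc(B2OC(C)(C)C(C)(C)O2)c1
F9 | step 2 | [3-methoxy-5-(prop-2-en-1-yl)phenyl]boronic acid | C=CCc1cc(OC)cc(B(O)O)c1
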